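The ten-membered carbocycle is disconnected at C2–C3 (germacrane numbering). C2 is allylic to the C1=C10 enoate and C3 hangs on the C4 stereocentre, so the bond is made as the new olefin of a cyclic dienoate: ring-closing ene–diene metathesis of the C4 vinyl group onto the terminal olefin of a 2-substituted pentadienoate, on a seco-triene that already carries the trans-fused γ-lactone (as its α-phosphonate), the C8 isobutyrate and all four stereocentres; lactone and ring-cis enoate act as turn elements. Diimide then saturates C2=C3. The C6–C8 triad comes from one Sharpless epoxidation and a 5-exo epoxide opening by a tethered phosphonoacetate, whose phosphonate finally delivers the exocyclic methylene.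

Key step: step 14

Remark on numbering: C6 carries the lactone oxygen, C7 is the ring-fusion CH, C8 carries the isobutyrate, C10 carries the CO2Me (C14), C1 is the olefinic CH, C2 and C3 are the ring CH2 groups, C4 carries CH2OH (C15), and C11–C13 are the lactone α-carbon, carbonyl and methylene. Descriptors given with these locants follow each compound's own CIP ranking.

Step 1
Reactants: 1 (4R)-4-benzyl-1,3-oxazolidin-2-one; 2 (2E)-but-2-enoyl chloride
Product: 3 (4R)-4-benzyl-3-[(2E)-but-2-enoyl]-1,3-oxazolidin-2-one
Conditions: n-BuLi, THF, −78 °C; then 2, −78 → 0 °C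
Reagents that add atoms: none
Why: N-acylation of the lithiated oxazolidinone by an acid chloride is the standard entry to Evans imides, and the bought benzyl stereocentre is the source of C4.

Step 2
Reactants: 3 (4R)-4-benzyl-3-[(2E)-but-2-enoyl]-1,3-oxazolidin-2-one; 4 tert-butyl bromoacetate
Product: 5 tert-butyl (3R)-3-{[(4R)-4-benzyl-2-oxo-1,3-oxazolidin-3-yl]carbonyl}pent-4-enoate
Conditions: NaN(SiMe3)2, THF, −78 °C; then 4, −78 → −40 °C
Reagents that add atoms: none
Why: Evans deconjugative α-alkylation: γ-deprotonation gives the chelated (Z)-dienolate, which is alkylated at the α-carbon on the face opposite the benzyl group, so the new vinyl-bearing centre (future C4, with C3 as its vinyl carbon) should be R.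

Step 3
Reactants: 5 tert-butyl (3R)-3-{[(4R)-4-benzyl-2-oxo-1,3-oxazolidin-3-yl]carbonyl}pent-4-enoate
Product: 6 tert-butyl (3R)-3-(hydroxymethyl)pent-4-enoate
Conditions: LiBH4, MeOH (1 equiv), Et2O, 0 °C
Reagents that add atoms: none
Why: Reductive cleavage of the imide by LiBH4 frees the primary alcohol (future C15) and the auxiliary, while the tert-butyl ester, the vinyl group and the stereocentre are untouched.

Step 4
Reactants: 6 tert-butyl (3R)-3-(hydroxymethyl)pent-4-enoate
Product: 7 tert-butyl (3R)-3-({[tert-butyl(dimethyl)silyl]oxy}methyl)pent-4-enoate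
Conditions: TBSCl, imidazole, CH2Cl2, 25 °C
Reagents that add atoms: tert-butyldimethylsilyl chloride, CC(C)(C)[Si](C)(C)Cl
Why: Silylation of a primary alcohol; the silyl ether keeps O15 out of the later acylations.

Step 5
Reactants: 7 tert-butyl (3R)-3-({[tert-butyl(dimethyl)silyl]oxy}methyl)pent-4-enoate
Product: 8 (3R)-3-({[tert-butyl(dimethyl)silyl]oxy}methyl)pent-4-enal
Conditions: i-Bu2AlH (1.05 equiv), CH2Cl2, −78 °C; Rochelle salt work-up
Reagents that add atoms: none
Why: Partial reduction of the ester at low temperature stops at the aluminium hemiacetal and gives the C6 aldehyde on work-up.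

Step 6
Reactants: 9 methyl (triphenyl-λ5-phosphanylidene)acetate; 10 3-bromoprop-1-yne
Product: 12 methyl 2-(triphenyl-λ5-phosphanylidene)pent-4-ynoate, via phosphonium bromide 11 (not isolated)
Conditions: 9 (2 equiv), EtOAc, reflux
Reagents that add atoms: none
Why: C-alkylation of the stabilised ylide by the propargylic bromide gives the phosphonium salt, which the second equivalent of 9 deprotonates (transylidation) to the α-substituted stabilised ylide.

Step 7
Reactants: 12 methyl 2-(triphenyl-λ5-phosphanylidene)pent-4-ynoate; 13 prop-2-enal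
Product: 14 methyl (2E)-2-(prop-2-yn-1-yl)penta-2,4-dienoate
Conditions: CH2Cl2, 0 → 25 °C
Reagents that add atoms: none
Why: Wittig olefination with an α-substituted stabilised ylide places the aldehyde residue trans to the ester, which is the C1=C10 geometry of the target.

Step 8
Reactants: 14 methyl (2E)-2-(prop-2-yn-1-yl)penta-2,4-dienoate
Product: 16 methyl (2E)-2-[(2E)-3-iodoprop-2-en-1-yl]penta-2,4-dienoate, via alkenylzirconocene chloride 15 (not isolated)
Conditions: Cp2Zr(H)Cl (1.1 equiv), THF, 25 °C; then I2, 0 °C
Reagents that add atoms: iodine, II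
Why: Hydrozirconation adds Zr–H syn and terminally to the alkyne faster than to olefins or esters, and iodinolysis with retention gives the (E)-vinyl iodide (C7).

Step 9
Reactants: 16 methyl (2E)-2-[(2E)-3-iodoprop-2-en-1-yl]penta-2,4-dienoate; 8 (3R)-3-({[tert-butyl(dimethyl)silyl]oxy}methyl)pent-4-enal
Product: 17 methyl (2E)-2-[(2E,4R,6R)-6-({[tert-butyl(dimethyl)silyl]oxy}methyl)-4-hydroxyocta-2,7-dien-1-yl]penta-2,4-dienoate
Conditions: CrCl2 (3 equiv), NiCl2 (0.1 equiv), N-[2-(4-isopropyl-4,5-dihydrooxazol-2-yl)-6-methylphenyl]methanesulfonamide (the enantiomer that delivers the R carbinol, 3.3 equiv), Et3N, THF, 25 °C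
Reagents that add atoms: none
Why: Nozaki–Hiyama–Kishi alkenylation joins C6 and C7 chemoselectively at the aldehyde with retention of the (E)-olefin; the chiral chromium–ligand complex should favour the 6R carbinol, and any 6S epimer is left behind in step 10.

Step 10
Reactants: 17 methyl (2E)-2-[(2E,4R,6R)-6-({[tert-butyl(dimethyl)silyl]oxy}methyl)-4-hydroxyocta-2,7-dien-1-yl]penta-2,4-dienoate
Product: 18 methyl (2E)-2-({(2R,3R)-3-[(1R,3R)-3-({[tert-butyl(dimethyl)silyl]oxy}methyl)-1-hydroxypent-4-en-1-yl]oxiran-2-yl}methyl)penta-2,4-dienoate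
Conditions: Ti(OiPr)4, D-(−)-diisopropyl tartrate, t-BuOOH, 4 Å MS, CH2Cl2, −20 °C
Reagents that add atoms: tert-butyl hydroperoxide, CC(C)(C)OO
Why: Sharpless asymmetric epoxidation touches only the allylic olefin; with the D-(−)-tartrate the 6R alcohol is the matched, fast-reacting epimer and should give the erythro trans-epoxide, so C7 and C8 are set in one event by reagent and C6 together.

Step 11
Reactants: 18 the erythro epoxy alcohol; 19 (diethoxyphosphoryl)acetic acid
Product: 20 (diethoxyphosphoryl)acetate ester of 18 at O6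
Conditions: DCC, DMAP (cat.), CH2Cl2, 0 → 25 °C
Reagents that add atoms: none
Why: Steglich esterification of the secondary alcohol tethers the future C11–C12 unit to O6 without disturbing the epoxide.

Step 12
Reactants: 20 (diethoxyphosphoryl)acetate ester of 18
Product: 21 trans-fused α-(diethoxyphosphoryl)-γ-lactone with free 8-OH (C11 epimers)
Conditions: LiN(SiMe3)2 (1.05 equiv), THF, −78 → 25 °C; then AcOH, −78 °C
Reagents that add atoms: none
Why: Intramolecular alkylation of the phosphonoacetate carbanion by the epoxide (5-exo-tet at the proximal carbon C7, the tethered form of the phosphonoacetate–epoxide route to α-phosphono lactones) forms C7–C11 with inversion at C7 while C6 and C8 keep their oxygens, which gives the trans lactone and the 8-alkoxide; the alkoxide is quenched internally by the acidic C11–H, and the resulting tertiary carbanion is too hindered to add to the tiglate-like dienoate.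

Step 13
Reactants: 21 trans-fused α-(diethoxyphosphoryl)-γ-lactone with free 8-OH
Product: 22 8-O-isobutyrate of 21 (seco-triene)
Conditions: isobutyric anhydride, DMAP (cat.), pyridine, CH2Cl2, 0 °C
Reagents that add atoms: isobutyric anhydride, CC(C)C(=O)OC(=O)C(C)C
Why: DMAP-catalysed acylation installs the isobutyrate of the target at once, before the γ-hydroxy ester can lactonise onto C14.

Step 14
Reactants: 22 8-O-isobutyrate seco-triene
Product: 23 ten-membered (2Z,1(10)E)-dienoate fused to the α-phosphono lactone
Conditions: second-generation Grubbs catalyst (10 mol %), toluene (0.5 mM), 80 °C, argon sparge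
Reagents that add atoms: none
Why: The ruthenium alkylidene loads onto the monosubstituted C4 vinyl group, undergoes [2+2] cycloaddition and cycloreversion with the terminal olefin of the dienoate and expels ethene, so that C2 and C3 are joined as a ring olefin (ene–diene ring-closing metathesis, well known for macrocyclic dienoates). The ten-membered carbocycle closes in the only mode open to it, because the internal C1=C10 olefin is trisubstituted, ester-bearing and inert, and the lactone methylene is still latent as the phosphonate. No stereocentre is formed; the new C2=C3 bond should be Z, since an E olefin next to the ring-cis C1=C10 bond is too strained in a ten-membered ring, and its geometry is erased in step 15. The selectivity needed is ring closure over oligomerisation, and it rests on high dilution, on removal of ethene, and on the trans-fused lactone and the cis-enoate as two turn elements that bring C2 and C3 together. The feature exploited is that C2 is allylic to the C1=C10 enoate, so the ring-closing olefin is part of a conjugated diene and the enoate geometry made in step 7 is carried through unchanged.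

Step 15
Reactants: 23 ten-membered (2Z,1(10)E)-dienoate
Product: 24 2,3-dihydro derivative of 23
Conditions: 2-nitrobenzenesulfonylhydrazide, Et3N, CH2Cl2, 25 °C
Reagents that add atoms: none
Why: Diimide reduction transfers H2 in a concerted syn step to the strained cis-disubstituted C2=C3 olefin much faster than to the trisubstituted, ester-conjugated C1=C10 olefin, and touches no other group.

Step 16
Reactants: 24 2,3-dihydro derivative of 23
Product: 25 15-alcohol (desilylated 24)
Conditions: HF·pyridine, pyridine, THF, 0 → 25 °C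
Reagents that add atoms: none
Why: Fluoride-mediated cleavage of the primary silyl ether is done while the lactone still carries the phosphonate, so the Michael-sensitive methylene lactone never meets fluoride or pyridine.

Step 17
Reactants: 25 15-alcohol
Product: 26 target, (4S,6R,7S,8R)-8-isobutyryloxy-15-hydroxy-4,5-dihydrogermacr-1(10)-en-6,12-olid-14-oic acid methyl ester with 11(13)-methylene
Conditions: HCHO (37 % aq.), K2CO3, THF, 0 → 25 °C
Reagents that add atoms: formaldehyde, C=O
Why: Horner–Wadsworth–Emmons olefination of the α-phosphono lactone with formaldehyde gives the α-methylene lactone under conditions mild enough for the isobutyrate, the methyl ester and the free alcohol.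

Compound list
1 | (4R)-4-benzyl-1,3-oxazolidin-2-one | O=C1N[C@H](Cc2ccccc2)CO1 | starting material
2 | (2E)-but-2-enoyl chloride | C/C=C/C(Cl)=O | starting material
3 | (4R)-4-benzyl-3-[(2E)-but-2-enoyl]-1,3-oxazolidin-2-one | C/C=C/C(=O)N1[C@H](Cc2ccccc2)COC1=O | intermediate
4 | tert-butyl bromoacetate | CC(C)(C)OC(=O)CBr | starting material
5 | tert-butyl (3R)-3-{[(4R)-4-benzyl-2-oxo-1,3-oxazolidin-3-yl]carbonyl}pent-4-enoate | C=C[C@@H](CC(=O)OC(C)(C)C)C(=O)N1[C@H](Cc2ccccc2)COC1=O | intermediate
6 | tert-butyl (3R)-3-(hydroxymethyl)pent-4-enoate | C=C[C@@H](CC(=O)OC(C)(C)C)CO | intermediate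
7 | tert-butyl (3R)-3-({[tert-butyl(dimethyl)silyl]oxy}methyl)pent-4-enoate | C=C[C@@H](CC(=O)OC(C)(C)C)CO[Si](C)(C)C(C)(C)C | intermediate
8 | (3R)-3-({[tert-butyl(dimethyl)silyl]oxy}methyl)pent-4-enal | C=C[C@@H](CC=O)CO[Si](C)(C)C(C)(C)C | intermediate
9 | methyl (triphenyl-λ5-phosphanylidene)acetate | COC(=O)C=P(c1ccccc1)(c1ccccc1)c1ccccc1 | starting material
10 | 3-bromoprop-1-yne | C#CCBr | starting material
11 | (1-methoxy-1-oxopent-4-yn-2-yl)triphenylphosphonium bromide | C#CCC(C(=O)OC)[P+](c1ccccc1)(c1ccccc1)c1ccccc1.[Br-] | intermediate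
12 | methyl 2-(triphenyl-λ5-phosphanylidene)pent-4-ynoate | C#CCC(C(=O)OC)=P(c1ccccc1)(c1ccccc1)c1ccccc1 | intermediate
13 | prop-2-enal | C=CC=O | starting material
14 | methyl (2E)-2-(prop-2-yn-1-yl)penta-2,4-dienoate | C#CC/C(C(=O)OC)=C\C=C | intermediate
15 | (E)-alkenylzirconocene chloride from 14 | Cl[Zr](C1C=CC=C1)(C1C=CC=C1)/C=C/C/C(C(=O)OC)=C\C=C | intermediate
16 | methyl (2E)-2-[(2E)-3-iodoprop-2-en-1-yl]penta-2,4-dienoate | I/C=C/C/C(C(=O)OC)=C\C=C | intermediate
17 | methyl (2E)-2-[(2E,4R,6R)-6-({[tert-butyl(dimethyl)silyl]oxy}methyl)-4-hydroxyocta-2,7-dien-1-yl]penta-2,4-dienoate (germacrane C4 R, C6 R) | C=C[C@H](CO[Si](C)(C)C(C)(C)C)C[C@@H](O)/C=C/C/C(C(=O)OC)=C\C=C | intermediate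
18 | methyl (2E)-2-({(2R,3R)-3-[(1R,3R)-3-({[tert-butyl(dimethyl)silyl]oxy}methyl)-1-hydroxypent-4-en-1-yl]oxiran-2-yl}methyl)penta-2,4-dienoate (erythro trans-epoxy alcohol; C4 R, C6 R, C7 R, C8 R) | C=C[C@H](CO[Si](C)(C)C(C)(C)C)C[C@@H](O)[C@H]1O[C@@H]1C/C(C(=O)OC)=C\C=C | intermediate
19 | (diethoxyphosphoryl)acetic acid | CCOP(=O)(CC(=O)O)OCC | starting material
20 | (diethoxyphosphoryl)acetate ester of 18 at O6 (all centres as in 18) | C=C[C@H](CO[Si](C)(C)C(C)(C)C)C[C@@H](OC(=O)CP(=O)(OCC)OCC)[C@H]1O[C@@H]1C/C(C(=O)OC)=C\C=C | intermediate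
21 | 3-(diethoxyphosphoryl)oxolan-2-one with the (2R)-2-(silyloxymethyl)but-3-enyl chain on C6 and the (1R,3E)-1-hydroxy-3-(methoxycarbonyl)hexa-3,5-dienyl chain on C7, trans across C6–C7 (C4 R, C6 R, C7 R, C8 R; C11 epimers) | CCOP(=O)(OCC)C1C(=O)O[C@H](C[C@@H](CO[Si](C)(C)C(C)(C)C)C=C)[C@H]1[C@H](O)C/C(C(=O)OC)=C\C=C | intermediate
22 | 8-O-isobutyrate of 21 (C4 R, C6 R, C7 S, C8 R; C11 epimers) | CCOP(=O)(OCC)C1C(=O)O[C@H](C[C@@H](CO[Si](C)(C)C(C)(C)C)C=C)[C@H]1[C@H](OC(=O)C(C)C)C/C(C(=O)OC)=C\C=C | intermediate
23 | ten-membered (2Z,1(10)E)-dienoate fused trans to the α-phosphono lactone, 8-isobutyrate, 15-silyl ether (C4 R, C6 R, C7 S, C8 R) | CCOP(=O)(OCC)C1C(=O)O[C@@H]2C[C@@H](CO[Si](C)(C)C(C)(C)C)/C=C\C=C(\C(=O)OC)C[C@@H](OC(=O)C(C)C)[C@@H]12 | intermediate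
24 | 2,3-dihydro derivative of 23 (C4 S, C6 R, C7 S, C8 R) | CCOP(=O)(OCC)C1C(=O)O[C@@H]2C[C@@H](CO[Si](C)(C)C(C)(C)C)CC/C=C(/C(=O)OC)C[C@@H](OC(=O)C(C)C)[C@@H]12 | intermediate
25 | 15-alcohol, desilylated 24 (C4 S, C6 R, C7 S, C8 R) | CCOP(=O)(OCC)C1C(=O)O[C@@H]2C[C@@H](CO)CC/C=C(/C(=O)OC)C[C@@H](OC(=O)C(C)C)[C@@H]12 | intermediate
26 | CNP0251148.1, (4S,6R,7S,8R)-configured methylene lactone | C=C1C(=O)O[C@@H]2C[C@@H](CO)CC/C=C(/C(=O)OC)C[C@@H](OC(=O)C(C)C)[C@@H]12 | target

Total step count: 17. Longest linear sequence: 14 steps (steps 1–5, then 9–17).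

Steps most likely to fail

Step 14. Ring closure may lose to intermolecular metathesis (oligomers) if the trans-fused lactone, the C8 ester and the C11 phosphonate hold the two olefin termini apart, or the catalyst may rest as the conjugated vinyl-alkylidene. The fallback reverses the order of the two ring constructions and sets out from 20. Its C6–C7 bond is still a free rotor and its trans-epoxide is a compact turn element of the kind found in germacrane epoxides. Ring-closing metathesis of 20 under the conditions of step 14 should give the macrocyclic epoxy phosphonoacetate F1. LiN(SiMe3)2 then effects the same 5-exo epoxide opening on the ring to give the cyclic hydroxy phosphono lactone F2, and isobutyrylation as in step 13 comes back to the route at 23.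

Step 12. The carbanion may attack the distal epoxide carbon C8 (six-membered lactone), or the cyclisation may be slow because the ester must reach its s-cis rotamer. Slow cyclisation would let lactonisation of the 8-alkoxide onto C14, or conjugate addition, compete. The fallback builds C7–C11 and C8–O by a carbene route and sets out from 17. Steglich esterification with 19 gives the allylic phosphonoacetate F3, and diazo transfer (4-acetamidobenzenesulfonyl azide, DBU, MeCN) gives the diazo ester F4. Rh2(OAc)4-catalysed intramolecular cyclopropanation of the (E)-C7=C8 olefin, on the face that leaves the C6 side chain on the convex side, gives the cyclopropane-fused phosphono lactone F5. Homoconjugate opening of this doubly activated cyclopropane at C8 by caesium isobutyrate (isobutyric acid, Cs2CO3, DMSO, 60 °C) with inversion should give the 8-isobutyrate directly. The fallback comes back to the route at 22 and bypasses steps 10–13.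

Step 15. Diimide may over-reduce the conjugated C1=C10 olefin or stall at the hindered ring olefin. The fallback replaces 1,2-reduction by a 1,4-hydrogenation and sets out from 23. H2 with (naphthalene)Cr(CO)3 in THF at 45 °C adds across the s-cis diene and should give the (Z)-β,γ-unsaturated ester F6 with the olefin at C1=C2. DBU in CH2Cl2 then moves the olefin into conjugation with the ester and comes back to the route at 24.

Further compounds
F1 | step 14 | macrocyclic epoxy phosphonoacetate: 20 closed between C2 and C3, (2Z,1(10)E)-diene, trans-7,8-epoxide | CCOP(=O)(OCC)CC(=O)O[C@@H]1C[C@@H](CO[Si](C)(C)C(C)(C)C)/C=C\C=C(\C(=O)OC)C[C@H]2O[C@H]12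
F2 | step 14 | cyclic hydroxy phosphono lactone: 23 with free 8-OH | CCOP(=O)(OCC)C1C(=O)O[C@@H]2C[C@@H](CO[Si](C)(C)C(C)(C)C)/C=C\C=C(\C(=O)OC)C[C@@H](O)[C@@H]12
F3 | step 12 | (diethoxyphosphoryl)acetate ester of 17 at O6 | C=C[C@H](CO[Si](C)(C)C(C)(C)C)C[C@@H](OC(=O)CP(=O)(OCC)OCC)/C=C/C/C(C(=O)OC)=C\C=C
F4 | step 12 | diazo(diethoxyphosphoryl)acetate ester of 17 at O6 | C=C[C@H](CO[Si](C)(C)C(C)(C)C)C[C@@H](OC(=O)C(=[N+]=[N-])P(=O)(OCC)OCC)/C=C/C/C(C(=O)OC)=C\C=C
F5 | step 12 | 1-(diethoxyphosphoryl)-3-oxabicyclo[3.1.0]hexan-2-one with C11 bonded to C7 and C8, C6 side chain on the convex face | CCOP(=O)(OCC)[C@]12C(=O)O[C@H](C[C@@H](CO[Si](C)(C)C(C)(C)C)C=C)[C@H]1[C@@H]2C/C(C(=O)OC)=C\C=C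
F6 | step 15 | (1Z)-β,γ-unsaturated ester: 23 after 1,4-addition of H2, C10 epimers | CCOP(=O)(OCC)C1C(=O)O[C@@H]2C[C@@H](CO[Si](C)(C)C(C)(C)C)C/C=C\C(C(=O)OC)C[C@@H](OC(=O)C(C)C)[C@@H]12
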